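Target: 4'-O-methylcupressuflavone (CNP0322111.0). Unit 1 is the 4'-methoxyflavone half and unit 2 is the apigenin half.

**Plan**
- Cuts, in order: the five O–benzyl bonds; O1–C2 of ring C of unit 1 (back to a 2'-hydroxychalcone); C4a–C8a of ring A of unit 1; the bond from pyranone C3 to C8 of unit 2; the CH2–C(=O) bond of the pyranone side chain.
- Enabling feature: ring A of unit 1 (C4a, C5, C6, C7, C8, C8a) carries oxygen on C5, C7 and C8a and the acyl carbon C4 on C4a. It is an acylphloroglucinol, a folded tetraketide that can be stored as a 4-hydroxy-2-pyranone whose C3 (future C8) already bears unit 2.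
- Forward, part 1: apigenin supplies unit 2 with all its rings and becomes the 8-boronate; triacetic acid lactone is lengthened by a 4-methoxycinnamoyl group; the two are joined at pyranone C3.
- Forward, part 2: the pyranone is turned into arene ring A (a chalcone). The two exposed phenols are benzylated so that only the hydroxyl next to the biaryl bond stays free, ring C closes through it, and hydrogenolysis ends the route.
- Stereochemistry: the target has no stereocentre. The E alkene comes from 4-methoxycinnamic acid and is consumed in ring C, and the 8,8'' axis forms racemic.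

Key step: step 8

Assumption: the SMILES fixes no sense for the hindered 8,8'' axis, so the racemic atropisomer mixture is taken as the target.

Step 1
Reactants: 1 apigenin (5,7,4'-trihydroxyflavone)
Product: 2 5,7,4'-tribenzyloxyflavone
Conditions: BnBr (4 equiv), K2CO3, DMF, 80 °C
Reagents that add atoms: benzyl bromide, BrCc1ccccc1
Why: Williamson ether synthesis: the 7- and 4'-phenoxides alkylate readily and the hydrogen-bonded 5-OH follows with excess halide in hot DMF, so that unit 2 enters the basic and organometallic steps without acidic protons and all its masks fall together in step 11.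

Step 2
Reactants: 2 5,7,4'-tribenzyloxyflavone
Product: 3 5,7,4'-tribenzyloxy-8-iodoflavone
Conditions: NIS (1.05 equiv), TFA (cat.), CH2Cl2–MeCN, 0 °C to rt, dark
Reagents that add atoms: N-iodosuccinimide, O=C1CCC(=O)N1I
Why: Electrophilic aromatic iodination: ring A with its two meta-related alkoxy donors is the most electron-rich arene, and in fully O-alkylated 5,7-dioxygenated flavones substitution goes to C8 because C6 is shielded on both sides by benzyloxy groups.

Step 3
Reactants: 3 5,7,4'-tribenzyloxy-8-iodoflavone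
Product: 4 5,7,4'-tribenzyloxyflavone-8-boronic acid pinacol ester
Conditions: HBpin, PdCl2(MeCN)2 (cat.), SPhos, Et3N, 1,4-dioxane, 80 °C
Reagents that add atoms: pinacolborane, CC1(C)OBOC1(C)C
Why: Palladium-catalysed Miyaura-type borylation with pinacolborane, for which the bulky electron-rich biaryl phosphine is the established choice with di-ortho-substituted electron-rich aryl iodides, while the flavone carbonyl and the benzyl ethers are inert.

Step 4
Reactants: 5 (E)-4-methoxycinnamic acid
Product: 7 (E)-N-methoxy-N-methyl-4-methoxycinnamamide, via acyl imidazole 6 (not isolated)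
Conditions: CDI, CH2Cl2, rt; then MeNH(OMe)·HCl, rt
Reagents that add atoms: N,O-dimethylhydroxylamine hydrochloride, CNOC.Cl; 1,1'-carbonyldiimidazole, O=C(n1ccnc1)n1ccnc1 (its imidazolyl group sits in 6 only)
Why: Amide formation through the acyl imidazole gives the Weinreb amide without touching the E alkene.

Step 5
Reactants: 8 4-hydroxy-6-methyl-2-pyranone (triacetic acid lactone); 7 (E)-N-methoxy-N-methyl-4-methoxycinnamamide
Product: 10 4-hydroxy-6-[(E)-4-(4-methoxyphenyl)-2-oxobut-3-enyl]-2-pyranone, via dilithio dianion 9 (not isolated)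
Conditions: 8, LiN(i-Pr)2 (2.1 equiv), THF–DMPU, −78 to −20 °C; then 7, −78 to 0 °C; 1 M HCl
Reagents that add atoms: lithium diisopropylamide, CC(C)[N-]C(C)C.[Li+] (its lithium sits in 9 only)
Why: Dianion acylation: the second deprotonation of the lithium pyranolate places the most reactive carbanion on the C6 methyl group, and the Weinreb amide takes it up at the carbonyl carbon and releases the ketone only on acidic work-up, which prevents over-addition, proton transfer from the more acidic product and conjugate addition.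

Step 6
Reactants: 10 4-hydroxy-6-[(E)-4-(4-methoxyphenyl)-2-oxobut-3-enyl]-2-pyranone
Product: 11 6-[(E)-4-(4-methoxyphenyl)-2-oxobut-3-enyl]-2-oxo-3-(phenyliodonio)-2H-pyran-4-olate (phenyliodonium ylide)
Conditions: PhI(OAc)2 (1.0 equiv), Na2CO3 (1.0 equiv), MeCN–H2O, 0 °C to rt
Reagents that add atoms: (diacetoxyiodo)benzene, CC(=O)OI(OC(C)=O)c1ccccc1
Why: Known formation of a stabilised phenyliodonium ylide from a cyclic β-dicarbonyl compound: one equivalent of mild base ionises only the vinylogous acid (4-OH), which is far more acidic than the side-chain methylene, so trivalent iodine is taken up at C3.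

Step 7
Reactants: 11 phenyliodonium ylide; 4 5,7,4'-tribenzyloxyflavone-8-boronic acid pinacol ester
Product: 12 3-(5,7,4'-tribenzyloxyflavon-8-yl)-4-hydroxy-6-[(E)-4-(4-methoxyphenyl)-2-oxobut-3-enyl]-2-pyranone
Conditions: Pd(P(t-Bu)3)2 (cat.), LiOH·H2O, DME–H2O, rt to 40 °C; then 1 M HCl
Reagents that add atoms: none
Why: Suzuki–Miyaura-type coupling in which zerovalent palladium inserts into the C3–iodine bond of the ylide with loss of iodobenzene, a reaction known for ylides of 4-hydroxy-2-pyranone-type and cyclic 1,3-dione substrates also with 2,6-disubstituted arylboron partners, which needs no O-protection and runs near room temperature so that protodeboronation and ylide rearrangement are held back.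

Step 8
Reactants: 12 3-(5,7,4'-tribenzyloxyflavon-8-yl)-4-hydroxy-6-[(E)-4-(4-methoxyphenyl)-2-oxobut-3-enyl]-2-pyranone
Product: 14 2',4',6'-trihydroxy-4-methoxy-3'-(5,7,4'-tribenzyloxyflavon-8-yl)chalcone, via tetraketide methyl ester 13 (not isolated)
Conditions: Mg(OMe)2 (8 equiv), MeOH–THF, reflux; then cold 1 M HCl
Reagents that add atoms: magnesium methoxide, C[O-].C[O-].[Mg+2] (its methoxy group sits in 13 only and leaves again as methanol)
Why: The side-chain carbon cannot reach the carbonyl of the intact lactone without building a strained bridged bicycle, so the lactone is first opened reversibly by methoxide to the magnesium chelate of tetraketide ester 13, whose C6 methylene (future C4a), acidified by the C5 and C7 carbonyls, adds to the ester carbonyl C1 (future C8a, the former pyranone C2), methoxide leaves, and enolisation gives phloroglucinol ring A with the former ring oxygen as the C5 hydroxyl. The closest known reaction type is the Mg(OMe)2-mediated Claisen (Dieckmann-type) aromatisation of 6-(2-oxoalkyl)-4-hydroxy-2-pyranones to acylphloroglucinols, the flask version of the chalcone synthase ring closure. Ring A closes in the 6-(enolexo)-exo-trig mode through the new C4a–C8a bond. No stereocentre is created, the E alkene is not touched and the biaryl axis stays racemic. The step needs C-acylation to beat aldol closure (C2 onto C7), return to the lactone, oxa-Michael addition to the enone and retro-Claisen cleavage; the flavonyl group on C2 makes the aldol adduct quaternary so that it cannot dehydrate to an arene and falls back, divalent magnesium folds the chain and keeps the 1,3-dicarbonyl units as chelated enolates that resist cleavage, and every competing event is reversible whereas formation of the aromatic magnesium phenoxide is not. A cold acid quench and prompt use in step 9 limit closure of 14 to flavanones.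

Step 9
Reactants: 14 2',4',6'-trihydroxy-4-methoxy-3'-(5,7,4'-tribenzyloxyflavon-8-yl)chalcone
Product: 15 4',6'-dibenzyloxy-2'-hydroxy-4-methoxy-3'-(5,7,4'-tribenzyloxyflavon-8-yl)chalcone
Conditions: BnBr (2.2 equiv), K2CO3, DMF, rt to 50 °C
Reagents that add atoms: benzyl bromide, BrCc1ccccc1
Why: Site-selective Williamson etherification, as in the known partial alkylation of 3-substituted phloroacylphenones: the unchelated 4'-OH reacts first and, of the two hydroxyls ortho to the carbonyl, the 6'-OH next to C5'–H is far more accessible than the 2'-OH wedged between the acyl group and the di-ortho-substituted flavonyl ring, after which the remaining 2'-OH is locked in a hydrogen bond to the carbonyl, while any flavanone formed from 14 re-opens under K2CO3 by retro-oxa-Michael reaction and drains into the same diether.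

Step 10
Reactants: 15 4',6'-dibenzyloxy-2'-hydroxy-4-methoxy-3'-(5,7,4'-tribenzyloxyflavon-8-yl)chalcone
Product: 17 5,7-dibenzyloxy-4'-methoxy-8-(5,7,4'-tribenzyloxyflavon-8-yl)flavone, via flavanone 16 (not isolated)
Conditions: I2 (10 mol %), DMSO, 120 °C
Reagents that add atoms: none
Why: Iodine–DMSO oxidative cyclisation of a 2'-hydroxychalcone (oxa-Michael closure to 16, then iodine-mediated dehydrogenation with DMSO as terminal oxidant): the only free hydroxyl is the one next to the biaryl bond, so O1–C2 can form only in the 8-linked sense, and a late loss of the benzyl group peri to the carbonyl would do no harm before step 11.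

Step 11
Reactants: 17 5,7-dibenzyloxy-4'-methoxy-8-(5,7,4'-tribenzyloxyflavon-8-yl)flavone
Product: 18 4'-O-methylcupressuflavone (target)
Conditions: H2 (1 atm), 10% Pd/C, THF–MeOH, rt
Reagents that add atoms: none
Why: Catalytic hydrogenolysis cleaves all five aryl benzyl ethers, whereas the aryl methyl ether is inert and the C2=C3 bonds of both flavones, being vinylogous esters conjugated to arenes, are not reduced at one atmosphere.

**Compound list**
1 | apigenin (5,7,4'-trihydroxyflavone) | O=c1cc(-c2ccc(O)cc2)oc2cc(O)cc(O)c12 | starting material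
2 | 5,7,4'-tribenzyloxyflavone | O=c1cc(-c2ccc(OCc3ccccc3)cc2)oc2cc(OCc3ccccc3)cc(OCc3ccccc3)c12 | intermediate
3 | 5,7,4'-tribenzyloxy-8-iodoflavone | Ic1c(OCc2ccccc2)cc(OCc2ccccc2)c2c(=O)cc(-c3ccc(OCc4ccccc4)cc3)oc12 | intermediate
4 | 5,7,4'-tribenzyloxyflavone-8-boronic acid pinacol ester | CC1(C)OB(OC1(C)C)c1c(OCc2ccccc2)cc(OCc2ccccc2)c2c(=O)cc(-c3ccc(OCc4ccccc4)cc3)oc12 | intermediate
5 | (E)-4-methoxycinnamic acid | COc1ccc(/C=C/C(=O)O)cc1 | starting material
6 | (E)-1-(4-methoxycinnamoyl)imidazole | COc1ccc(/C=C/C(=O)n2ccnc2)cc1 | intermediate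
7 | (E)-N-methoxy-N-methyl-4-methoxycinnamamide | COc1ccc(/C=C/C(=O)N(C)OC)cc1 | intermediate
8 | 4-hydroxy-6-methyl-2-pyranone (triacetic acid lactone) | Cc1cc(O)cc(=O)o1 | starting material
9 | dilithio dianion of 8 (4-olate and C6 methylene carbanion) | [Li+].[Li+].[CH2-]c1cc([O-])cc(=O)o1 | intermediate
10 | 4-hydroxy-6-[(E)-4-(4-methoxyphenyl)-2-oxobut-3-enyl]-2-pyranone | COc1ccc(/C=C/C(=O)Cc2cc(O)cc(=O)o2)cc1 | intermediate
11 | 6-[(E)-4-(4-methoxyphenyl)-2-oxobut-3-enyl]-2-oxo-3-(phenyliodonio)-2H-pyran-4-olate | COc1ccc(/C=C/C(=O)Cc2cc([O-])c([I+]c3ccccc3)c(=O)o2)cc1 | intermediate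
12 | 3-(5,7,4'-tribenzyloxyflavon-8-yl)-4-hydroxy-6-[(E)-4-(4-methoxyphenyl)-2-oxobut-3-enyl]-2-pyranone | COc1ccc(/C=C/C(=O)Cc2cc(O)c(-c3c(OCc4ccccc4)cc(OCc4ccccc4)c4c(=O)cc(-c5ccc(OCc6ccccc6)cc5)oc34)c(=O)o2)cc1 | intermediate
13 | methyl (E)-2-(5,7,4'-tribenzyloxyflavon-8-yl)-9-(4-methoxyphenyl)-3,5,7-trioxonon-8-enoate (magnesium chelate in the flask, drawn neutral; C2 racemic and enolisable) | COC(=O)C(C(=O)CC(=O)CC(=O)/C=C/c1ccc(OC)cc1)c1c(OCc2ccccc2)cc(OCc2ccccc2)c2c(=O)cc(-c3ccc(OCc4ccccc4)cc3)oc12 | intermediate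
14 | 2',4',6'-trihydroxy-4-methoxy-3'-(5,7,4'-tribenzyloxyflavon-8-yl)chalcone | COc1ccc(/C=C/C(=O)c2c(O)cc(O)c(-c3c(OCc4ccccc4)cc(OCc4ccccc4)c4c(=O)cc(-c5ccc(OCc6ccccc6)cc5)oc34)c2O)cc1 | intermediate
15 | 4',6'-dibenzyloxy-2'-hydroxy-4-methoxy-3'-(5,7,4'-tribenzyloxyflavon-8-yl)chalcone | COc1ccc(/C=C/C(=O)c2c(OCc3ccccc3)cc(OCc3ccccc3)c(-c3c(OCc4ccccc4)cc(OCc4ccccc4)c4c(=O)cc(-c5ccc(OCc6ccccc6)cc5)oc34)c2O)cc1 | intermediate
16 | 5,7-dibenzyloxy-4'-methoxy-8-(5,7,4'-tribenzyloxyflavon-8-yl)flavanone (C2 racemic) | COc1ccc(C2CC(=O)c3c(OCc4ccccc4)cc(OCc4ccccc4)c(-c4c(OCc5ccccc5)cc(OCc5ccccc5)c5c(=O)cc(-c6ccc(OCc7ccccc7)cc6)oc45)c3O2)cc1 | intermediate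
17 | 5,7-dibenzyloxy-4'-methoxy-8-(5,7,4'-tribenzyloxyflavon-8-yl)flavone | COc1ccc(-c2cc(=O)c3c(OCc4ccccc4)cc(OCc4ccccc4)c(-c4c(OCc5ccccc5)cc(OCc5ccccc5)c5c(=O)cc(-c6ccc(OCc7ccccc7)cc6)oc45)c3o2)cc1 | intermediate
18 | 4'-O-methylcupressuflavone (8,8''-biapigenin 4'-methyl ether, racemic axis) | COc1ccc(-c2cc(=O)c3c(O)cc(O)c(-c4c(O)cc(O)c5c(=O)cc(-c6ccc(O)cc6)oc45)c3o2)cc1 | target

**Step count**
Total: 11 steps. Longest linear sequence: 8 steps (1, 2, 3, 7, 8, 9, 10, 11). The branch 4, 5, 6 is equally long up to step 7.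

**Steps most likely to fail**

**Step 7.**
- Risk: transmetalation at a boron atom flanked by two oxygen substituents is slow. Protodeboronation, phenyl transfer from iodine and thermal aryl migration within the ylide may then overtake the coupling.
- Fallback: a Pinhey arylation, that is ligand coupling at tetravalent lead in place of palladium catalysis. It sets out from iodide 3 and the free pyranone 10 and comes back at 12.
- Stannylation of 3 with (Bu3Sn)2 and Pd(PPh3)4 in toluene at reflux should give 5,7,4'-tribenzyloxy-8-(tributylstannyl)flavone F1.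
- Tin–lead exchange with Pb(OAc)4 and catalytic Hg(OAc)2 in CHCl3 should give (5,7,4'-tribenzyloxyflavon-8-yl)lead triacetate F2.
- F2 is treated in the same flask with 10 and pyridine at 40–60 °C and should arylate C3 of the vinylogous acid to give 12.
- This ligand coupling is helped rather than slowed by ortho substituents, and steps 3 and 6 fall away.

**Step 8.**
- Risk: methoxide or a chain enolate oxygen may add to the cinnamoyl enone, or retro-Claisen cleavage may shed the cinnamoyl group, faster than the hindered ester carbonyl next to the aryl-bearing carbon is attacked. The anionic pyranone may also resist methanolysis.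
- Fallback: the same C4a–C8a Claisen closure is kept but run without an enone, and the styryl part is added afterwards by aldol condensation. It sets out from 8 (through dianion 9) and boronate 4 and comes back at 15.
- Acylation of 9 with N-methoxy-N-methylacetamide should give 4-hydroxy-6-(2-oxopropyl)-2-pyranone F3.
- PhI(OAc)2 and Na2CO3 should give 2-oxo-6-(2-oxopropyl)-3-(phenyliodonio)-2H-pyran-4-olate F4.
- Coupling with 4 as in step 7 should give 3-(5,7,4'-tribenzyloxyflavon-8-yl)-4-hydroxy-6-(2-oxopropyl)-2-pyranone F5.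
- Mg(OMe)2 in MeOH–THF should take F5 through methyl 2-(5,7,4'-tribenzyloxyflavon-8-yl)-3,5,7-trioxooctanoate F6 to 2,4,6-trihydroxy-3-(5,7,4'-tribenzyloxyflavon-8-yl)acetophenone F7.
- BnBr (2.2 equiv) and K2CO3 in DMF should give 4,6-dibenzyloxy-2-hydroxy-3-(5,7,4'-tribenzyloxyflavon-8-yl)acetophenone F8.
- Claisen–Schmidt condensation of F8 with 4-methoxybenzaldehyde (KOH, EtOH–THF, rt) should give 15.

**Step 9.**
- Risk: discrimination between the two hydroxyls ortho to the carbonyl may be poor. C-benzylation at C5' or over-alkylation may also interfere.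
- Fallback: regiocontrol by protection is given up in favour of undirected ring closure and separation. It sets out from 14 and comes back at 18.
- I2 (cat.) in DMSO at 120 °C on unprotected 14 should close ring C through either ortho hydroxyl.
- This should give 5,7-dihydroxy-4'-methoxy-8-(5,7,4'-tribenzyloxyflavon-8-yl)flavone F9 together with 5,7-dihydroxy-4'-methoxy-6-(5,7,4'-tribenzyloxyflavon-8-yl)flavone F10.
- The two isomers are separated by chromatography, and hydrogenolysis of F9 (H2, 10% Pd/C, THF–MeOH) should give 18.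

**Further compounds**
F1 | step 7 | 5,7,4'-tribenzyloxy-8-(tributylstannyl)flavone | CCCC[Sn](CCCC)(CCCC)c1c(OCc2ccccc2)cc(OCc2ccccc2)c2c(=O)cc(-c3ccc(OCc4ccccc4)cc3)oc12
F2 | step 7 | (5,7,4'-tribenzyloxyflavon-8-yl)lead triacetate | CC(=O)O[Pb](OC(C)=O)(OC(C)=O)c1c(OCc2ccccc2)cc(OCc2ccccc2)c2c(=O)cc(-c3ccc(OCc4ccccc4)cc3)oc12
F3 | step 8 | 4-hydroxy-6-(2-oxopropyl)-2-pyranone | CC(=O)Cc1cc(O)cc(=O)o1
F4 | step 8 | 2-oxo-6-(2-oxopropyl)-3-(phenyliodonio)-2H-pyran-4-olate | CC(=O)Cc1cc([O-])c([I+]c2ccccc2)c(=O)o1
F5 | step 8 | 3-(5,7,4'-tribenzyloxyflavon-8-yl)-4-hydroxy-6-(2-oxopropyl)-2-pyranone | CC(=O)Cc1cc(O)c(-c2c(OCc3ccccc3)cc(OCc3ccccc3)c3c(=O)cc(-c4ccc(OCc5ccccc5)cc4)oc23)c(=O)o1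
F6 | step 8 | methyl 2-(5,7,4'-tribenzyloxyflavon-8-yl)-3,5,7-trioxooctanoate | COC(=O)C(C(=O)CC(=O)CC(C)=O)c1c(OCc2ccccc2)cc(OCc2ccccc2)c2c(=O)cc(-c3ccc(OCc4ccccc4)cc3)oc12
F7 | step 8 | 2,4,6-trihydroxy-3-(5,7,4'-tribenzyloxyflavon-8-yl)acetophenone | CC(=O)c1c(O)cc(O)c(-c2c(OCc3ccccc3)cc(OCc3ccccc3)c3c(=O)cc(-c4ccc(OCc5ccccc5)cc4)oc23)c1O
F8 | step 8 | 4,6-dibenzyloxy-2-hydroxy-3-(5,7,4'-tribenzyloxyflavon-8-yl)acetophenone | CC(=O)c1c(OCc2ccccc2)cc(OCc2ccccc2)c(-c2c(OCc3ccccc3)cc(OCc3ccccc3)c3c(=O)cc(-c4ccc(OCc5ccccc5)cc4)oc23)c1O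
F9 | step 9 | 5,7-dihydroxy-4'-methoxy-8-(5,7,4'-tribenzyloxyflavon-8-yl)flavone | COc1ccc(-c2cc(=O)c3c(O)cc(O)c(-c4c(OCc5ccccc5)cc(OCc5ccccc5)c5c(=O)cc(-c6ccc(OCc7ccccc7)cc6)oc45)c3o2)cc1
F10 | step 9 | 5,7-dihydroxy-4'-methoxy-6-(5,7,4'-tribenzyloxyflavon-8-yl)flavone | COc1ccc(-c2cc(=O)c3c(O)c(-c4c(OCc5ccccc5)cc(OCc5ccccc5)c5c(=O)cc(-c6ccc(OCc7ccccc7)cc6)oc45)c(O)cc3o2)cc1
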